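The ochre run, charged with 1.1 M of starting material, ended in a first-order tail whose constant I read as 1.13 /d between 4.00 d and 5.00 d. The violet flask, the one asked about, has the same reagent and catalyst charges but 1.6 M of starting material.

in all of them: reagent 2.08 M; free catalyst 46 mM (in portions, 3)
- violet: starting material 1.6 M; the very flask that is asked about, followed so far; portions every 30 h
- ochre: starting material 1.1 M; run made earlier; portions every 30 h
- flask: starting material 1.6 M; the portions of free catalyst follow each other after 30 h, the first at the start; time 15 d

- violet (time / d: starting material / %, target / %): 0.333: 94.6, 5.7; 0.833: 86.2, 13.6; 1.67: 68.2, 31.6; 2.50: 48.2, 51.9; 3.00: 34.0, 66.6; 5.00: 10.1, 90.0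
- ochre (time / d: starting material / %, target / %): 1.67: 63.6, 36.8; 4.00: 11.1, 88.8; 5.00: 3.6, 96.0; 8.00: 0.2, 100.3; 10.0: 0, 100.7

(readings scatter by 0.3 percentage points)

- the state of affairs at 15 d: stopped, and by what, or still going (the reagent has run out first / no working catalyst is left / all of the starting material has reacted / it is still moving)
- how much of the starting material has reacted by 15 d
- how much target there is at 15 d, in percent of the starting material charged
- amount of target if the flask were left three thousand times as long, in percent of the starting material charged

- the reaction counts as stopped when no species that holds the starting material changes by six tenths of a point or more over the second half of the time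

One thing looked contradictory. At 5.00 d the violet flask showed 90.0% of target, so a count of one reagent per target left 0.640 M of reagent on paper, yet its slope from 3.00 d to 5.00 d was 0.607 /d, about half of ochre's constant.

I solved the two ends and joined them. The early end was the violet reading at 3.00 d, later than the last portion. At the late end I supposed that starting material approached a residue, not zero, at ochre's constant. Over that interval the constant leaves a fraction 0.105 of the gap, which puts the residue at 7.29%, a reading carrying the scatter of its inputs. The violet columns add to 100% at 5.00 d, so any reagent lost went by a route holding no starting material. On that supposition the loss comes to 0.597 M, the reagent tax, meaning reagent charged less target made. My own reckoning therefore stopped the violet flask near 92.7% conversion, with reagent exhausted.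

The forecast differed: all of the starting material has reacted, with 99.8% reacted, 99.8% of target and 100% in the long run, on the ground “I see no clear sign of a stall”.

The violet flask gave this: the reagent has run out first, with 90.7% reacted, 90.7% of target and 90.7% in the long run.

2 reagent → self-condensation product (k = 0.00280 /M/h); 2 free catalyst ⇌ resting dimer, settled at all times (K = 8.90 /M); reagent + free catalyst → catalyst intermediate A (k = 11.0 /M/h); catalyst intermediate C → free catalyst + target (k = 7.20 /h); catalyst intermediate A → catalyst intermediate B (k = 1.90 /h); starting material + catalyst intermediate B → catalyst intermediate C (k = 0.990 /M/h) Reagent, the limiting reagent, stood at 0% of its charge at 15.0 d. At 2.21 d the binding of reagent to free catalyst used reagent 5.2 times as fast as self-condensation. Even so, the 0.314 M of self-condensation product at the end holds 0.628 M of reagent, beside my tax of 0.597 M. Scaling that tax by the square of the charge, the order of self-condensation, gives 0.0950 M for the neighbour charged with 0.83 M of reagent, hence 45.9% conversion; that neighbour gave 47.1%.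

The data come from a simulation for an exercise; scatter was added.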